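**Assumption:** the target has no stereocentre or stereogenic double bond, so "single enantiomer" needs no stereocontrol; the side chain is read as unbranched n‑C33H67 (tritriacontyl).

## Retrosynthetic overview

1. Avoided: the usual o‑hydroxyacetophenone + acyl donor route (Baker–Venkataraman/Claisen, cyclodehydration, O‑demethylation).
2. 13 ⇒ 12 by chelation‑controlled 7‑O‑methylation as the last step; no protecting groups are used anywhere.
3. Key step: 12 ⇒ phloroglucinol 9 + β‑keto ester 8 by thermal acylketene [3+3] annulation (Mentzer). It forms C4–C4a and O1–C2; the pyranone is the only ring made (the benzene ring is bought), and the C3 symmetry of 9 removes any regiochemical question.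
4. 8 ⇒ C34 acid 5 + Meldrum's acid 6; 5 ⇒ 1‑bromodocosane 1 + 12‑bromododecanoic acid 2 by Cu‑catalysed sp3–sp3 Grignard coupling (C22 + C12).

## Route

**Step 1**
Reactants: 1 1‑bromodocosane; 2 12‑bromododecanoic acid
Product: 5 tetratriacontanoic acid, via docosylmagnesium bromide 3 (not isolated), via chloromagnesium 12-bromododecanoate 4 (not isolated)
Conditions: (a) 1, Mg, THF, 50 °C; (b) 2, MeMgCl (1.0 equiv), THF, −20 °C; (c) 3 (1.3 equiv) added to 4, Li2CuCl4 (3 mol %), THF, −10 → 25 °C; 1 M HCl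
Reagents that add atoms: none
Why: Kochi‑type Cu‑catalysed sp3–sp3 Grignard cross‑coupling of a primary bromide is fast at low temperature and the pre‑formed halomagnesium carboxylate is inert to the Grignard, so two commodity even‑carbon fragments give the C34 acid in one operation; no stereocentre is formed.

**Step 2**
Reactants: 5 tetratriacontanoic acid; 6 Meldrum's acid (2,2‑dimethyl‑1,3‑dioxane‑4,6‑dione)
Product: 8 ethyl 3‑oxohexatriacontanoate, via acyl Meldrum's acid 7 (not isolated)
Conditions: DCC (1.1 equiv), DMAP (1.5 equiv), CHCl3, 40 °C; filter, aq. KHSO4 wash, concentrate; then EtOH–toluene (1:1), reflux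
Reagents that add atoms: ethanol, CCO
Why: Oikawa–Yonemitsu β‑keto ester synthesis: Steglich‑type C‑acylation of Meldrum's acid, then ethanolysis through the acylketene with loss of acetone and CO2, adds exactly the two carbons that become C3 and C4 of the pyranone.

**Step 3**
Reactants: 8 ethyl 3‑oxohexatriacontanoate; 9 phloroglucinol (benzene‑1,3,5‑triol)
Product: 12 5,7‑dihydroxy‑2‑tritriacontyl‑4H‑chromen‑4‑one, via acylketene 10 (not isolated), via aryl 1,3-diketone 11 (not isolated)
Conditions: 9 (anhydrous, 3 equiv), Ph2O, 245 °C, N2 sweep (EtOH and H2O distilled out), 1.5 h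
Reagents that add atoms: none
Why: Mentzer pyrone synthesis (acid‑free thermal annulation): 8 loses EtOH to acylketene 10, which C‑acylates the very electron‑rich, C3‑symmetric phloroglucinol, and the o‑hydroxyaryl 1,3‑diketone 11 cyclodehydrates to the 4‑pyranone, while the absence of acid disfavours the Pechmann coumarin pathway and excess 9 suppresses double annulation; no stereocentre is formed.

**Step 4**
Reactants: 12 5,7‑dihydroxy‑2‑tritriacontyl‑4H‑chromen‑4‑one
Product: 13 5‑hydroxy‑7‑methoxy‑2‑tritriacontyl‑4H‑chromen‑4‑one (target)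
Conditions: MeI (1.1 equiv), K2CO3 (1.2 equiv), DMF–THF (1:1), 45 °C
Reagents that add atoms: iodomethane, CI
Why: Regioselective Williamson O‑methylation: the 7‑OH is the more acidic, non‑chelated phenol whereas the 5‑OH is locked in a hydrogen bond to the C4 carbonyl, so one equivalent of MeI with mild base alkylates only O7.

## Compound list

1 | 1‑bromodocosane | CCCCCCCCCCCCCCCCCCCCCCBr | starting material
2 | 12‑bromododecanoic acid | OC(=O)CCCCCCCCCCCBr | starting material
3 | docosylmagnesium bromide | CCCCCCCCCCCCCCCCCCCCCC[Mg]Br | intermediate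
4 | chloromagnesium 12‑bromododecanoate | BrCCCCCCCCCCCC(=O)O[Mg]Cl | intermediate
5 | tetratriacontanoic acid | CCCCCCCCCCCCCCCCCCCCCCCCCCCCCCCCCC(=O)O | intermediate
6 | Meldrum's acid (2,2‑dimethyl‑1,3‑dioxane‑4,6‑dione) | CC1(C)OC(=O)CC(=O)O1 | starting material
7 | 5‑(1‑hydroxytetratriacontylidene)‑2,2‑dimethyl‑1,3‑dioxane‑4,6‑dione (acyl Meldrum's acid, enol form) | CCCCCCCCCCCCCCCCCCCCCCCCCCCCCCCCCC(O)=C1C(=O)OC(C)(C)OC1=O | intermediate
8 | ethyl 3‑oxohexatriacontanoate | CCCCCCCCCCCCCCCCCCCCCCCCCCCCCCCCCC(=O)CC(=O)OCC | intermediate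
9 | phloroglucinol (benzene‑1,3,5‑triol) | Oc1cc(O)cc(O)c1 | starting material
10 | 3‑oxohexatriacont‑1‑en‑1‑one (tetratriacontanoylketene) | CCCCCCCCCCCCCCCCCCCCCCCCCCCCCCCCCC(=O)C=C=O | intermediate
11 | 1‑(2,4,6‑trihydroxyphenyl)hexatriacontane‑1,3‑dione | CCCCCCCCCCCCCCCCCCCCCCCCCCCCCCCCCC(=O)CC(=O)c1c(O)cc(O)cc1O | intermediate
12 | 5,7‑dihydroxy‑2‑tritriacontyl‑4H‑chromen‑4‑one | CCCCCCCCCCCCCCCCCCCCCCCCCCCCCCCCCc1cc(=O)c2c(O)cc(O)cc2o1 | intermediate
13 | 5‑hydroxy‑7‑methoxy‑2‑tritriacontyl‑4H‑chromen‑4‑one | CCCCCCCCCCCCCCCCCCCCCCCCCCCCCCCCCc1cc(=O)c2c(O)cc(OC)cc2o1 | target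

## Step count and risks

Total step count: 4. Longest linear sequence: 4 steps (1 → 5 → 8 → 12 → 13); 2, 6 and 9 enter as purchased partners.

**Step 3 (Mentzer annulation) is the most likely to fail.** The risks are the coumarin (Pechmann) isomer, poor mixing of the waxy ester with the polar triol, and thermal decomposition. The fallback gives up the phenol annulation for a stepwise 1,3‑diketone route with the oxygens differentiated from the start; it sets out from 5 and comes back at 13, bypassing steps 2–4. Acid 5 with SOCl2 (toluene, 70 °C) gives tetratriacontanoyl chloride F1. F1 C‑acylates the lithium dianion of commercial 2'‑hydroxy‑4',6'‑dimethoxyacetophenone (LiHMDS 3 equiv, THF, −78 °C → rt) to give 1‑(2‑hydroxy‑4,6‑dimethoxyphenyl)hexatriacontane‑1,3‑dione F2. Cyclodehydration (cat. H2SO4, AcOH, 100 °C) gives 5,7‑dimethoxy‑2‑tritriacontyl‑4H‑chromen‑4‑one F3. BCl3 (CH2Cl2, −10 °C → rt) then cleaves only the peri 5‑OMe through the carbonyl chelate to give 13.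

**Step 1 (Cu‑catalysed Grignard coupling) is the second risk.** Wurtz homocoupling and precipitation of the C22 Grignard can erode the yield. The fallback replaces it with a Pd‑catalysed alkyl–alkyl Suzuki–Miyaura coupling; it sets out from 2 and comes back at 5. Fischer esterification of 2 (MeOH, cat. H2SO4) gives methyl 12‑bromododecanoate F4. Commercial 1‑docosene is hydroborated with 9‑BBN‑H (THF, 60 °C) to 9‑docosyl‑9‑borabicyclo[3.3.1]nonane F5. F4 and F5 are coupled (Pd(OAc)2 4 mol %, PCy3 8 mol %, K3PO4·H2O, THF, rt) to methyl tetratriacontanoate F6. Saponification (LiOH, THF–H2O, 60 °C; then H3O+) returns 5.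

**Step 2 (β‑keto ester formation) is the third risk.** The C34 acid is poorly soluble for the DCC coupling and 7 can decompose on handling. The fallback is a Masamune–Brooks decarboxylative Claisen with a different C2 donor; it sets out from 5 and comes back at 8. Acid 5 with CDI (THF, 50 °C) gives 1‑(1H‑imidazol‑1‑yl)tetratriacontan‑1‑one F7. F7 is treated with potassium ethyl malonate/MgCl2/Et3N (THF, 50 °C) and worked up with acid, with loss of CO2, to give 8.

## Further compounds

F1 | step 3 | tetratriacontanoyl chloride | CCCCCCCCCCCCCCCCCCCCCCCCCCCCCCCCCC(=O)Cl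
F2 | step 3 | 1‑(2‑hydroxy‑4,6‑dimethoxyphenyl)hexatriacontane‑1,3‑dione | CCCCCCCCCCCCCCCCCCCCCCCCCCCCCCCCCC(=O)CC(=O)c1c(O)cc(OC)cc1OC
F3 | step 3 | 5,7‑dimethoxy‑2‑tritriacontyl‑4H‑chromen‑4‑one | CCCCCCCCCCCCCCCCCCCCCCCCCCCCCCCCCc1cc(=O)c2c(OC)cc(OC)cc2o1
F4 | step 1 | methyl 12‑bromododecanoate | COC(=O)CCCCCCCCCCCBr
F5 | step 1 | 9‑docosyl‑9‑borabicyclo[3.3.1]nonane | CCCCCCCCCCCCCCCCCCCCCCB1C2CCCC1CCC2
F6 | step 1 | methyl tetratriacontanoate | CCCCCCCCCCCCCCCCCCCCCCCCCCCCCCCCCC(=O)OC
F7 | step 2 | 1‑(1H‑imidazol‑1‑yl)tetratriacontan‑1‑one | CCCCCCCCCCCCCCCCCCCCCCCCCCCCCCCCCC(=O)n1ccnc1
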